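Which form holds most of the starting material after 10 h in gamma, delta and theta, three flasks that differ in the partner charged, and how much of it stands there?

all flasks: starting material 45 mM

| charge | partner | second substrate | third substrate | remark | time |
|---|---|---|---|---|---|
| Monday's | 110 mM | 9 mM | 9 mM | run made earlier |  |
| Sunday's | 730 mM | 9 mM | 9 mM | run made earlier |  |
| gamma | 510 mM | 9.00 mM | 9.00 mM |  | 10 h |
| delta | 200 mM | 9.00 mM | 9.00 mM |  | 10 h |
| theta | 81.0 mM | 9.00 mM | 9.00 mM |  | 10 h |

- Monday's (time / h: starting material / %, target / %): 1.33: 88.1, 11.4; 3.00: 77.9, 18.9; 4.00: 75.0, 21.9; 6.00: 70.3, 29.1; 8.00: 67.8, 34.1; 10.0: 64.2, 34.4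
- Sunday's (time / h: starting material / %, target / %): 0.500: 72.2, 26.1; 1.50: 42.9, 57.6; 3.00: 21.9, 77.9; 4.00: 14.1, 85.3; 6.00: 9.0, 92.3; 8.00: 6.1, 93.7; 10.0: 1.7, 97.2

(each reading ± 1 percentage point)

* which of these there is most of at the end, counted by the starting material in it, gamma (starting material / target)
* which of these there is most of at the end, counted by the starting material in it, delta (starting material / target)
* which of these there is most of at the end, counted by the starting material in it, theta (starting material / target)
* how much there is at the end of the one of these that leads, in percent of the starting material charged: gamma
* how much there is at the end of the one of these that leads, in percent of the starting material charged: delta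
* how much there is at the end of the one of these that leads, in percent of the starting material charged: theta

- the numbers in the tables scatter by 1 percentage point (one standard deviation)
- steps thought possible: starting material + partner -> target; second substrate + partner -> second product; third substrate + partner -> third product; 2 second substrate -> homo dimer; partner -> decomposed reagent

Progress is measured by the exponent x = ln(charged/remaining), which grows at a rate proportional to the partner present if the step is first order in the starting material and in partner. Sunday's first reading gives a rate per mM of partner, k = 8.92 × 10⁻⁴ mM⁻¹ h⁻¹. At 4.00 h, x per mM of partner charged reads 0.00268 mM⁻¹ on Sunday and 0.00262 mM⁻¹ on Monday, so the two runs lie on a common curve, and that curve bends. Here x per mM at the end of Monday's run is taken as the reckoning's measure: the yield of partner, s = 0.00403 mM⁻¹. Then T = s/k = 4.51 h is partner's working time: the flask acts as if the whole charge had lasted that long, less than the time asked.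

Each flask has its own conversion time, τ = 1/(k × partner charged), and the ladder runs as follows. Gamma's τ is 2.20 h, shorter than T, so gamma converts while partner is still strong. Delta's τ is 5.60 h, a little longer than T, so partner fades at about one τ. Theta's τ is 13.8 h, longer even than the time asked, so theta stalls early. The end exponent is s × charge, and the lead passes to the target above 0.693, where half remains. This reckoning gives target 87.2% in gamma and 55.3% in delta, and starting material 72.2% in theta.

The forecast, resting on the same slowing (“Conversion therefore stalls”), says target at 88% (83% to 92%) for gamma, target at 55% (50% to 60%) for delta, and starting material at 72% (68% to 77%) for theta. For gamma it stands slightly higher than the reckoning above.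

The flasks give target at 89.3% in gamma, target at 56.2% in delta, and starting material at 72.6% in theta.

    starting material + partner → target (k = 0.930 M⁻¹ h⁻¹)
    second substrate + partner → second product (k = 0.140 M⁻¹ h⁻¹)
    third substrate + partner → third product (k = 2.90 M⁻¹ h⁻¹)
    2 second substrate → homo dimer (k = 2.10 M⁻¹ h⁻¹)
    partner → decomposed reagent (k = 0.150 h⁻¹)

Delta's end gives x per mM of 0.00413 mM⁻¹, beside the 0.00403 mM⁻¹ read from Monday's run. The same reckoning goes to a further flask, like delta but charged with 50 mM of partner. Its τ is 22.4 h, and its end exponent s × charge is 0.201, below the value where the lead passes, so starting material is reckoned to lead at 81.8%. That flask ends with starting material leading, at 82.3%, and target at 17.7%.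

The readings are calculated with constants of no real substance, and the scatter is random.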